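The constants of this coupling have to be read from the noon run, in which solid substrate dissolves and the dissolved starting material meets the coupling partner.

- noon: solid substrate 1 M; coupling partner 1 equiv; run made earlier
- flask: solid substrate 2.0 M; coupling partner 1.00 equiv; time 2.0 h

noon run (percent of the solid substrate charged)

| time / min | solid substrate / % | product / % |
|---|---|---|
| 10.0 | 66.3 | 7.0 |
| 15.0 | 52.1 | 12.7 |
| 20.0 | 37.8 | 20.4 |
| 30.0 | 14.8 | 34.8 |
| 50.0 | 0 | 57.9 |
| 80.0 | 0.1 | 73.3 |
| 120 | 0 | 81.2 |

(each reading ± 0.3 percentage points)

- solid substrate is a solid; its amount is given per volume of the solution
- the analysis behind the earlier runs scatters by 0.3 percentage points, standard deviation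
- at the start none of the solid substrate is in solution
- what has only dissolved of solid substrate counts as not reacted
- starting material means what is dissolved; the solid is not counted in it
- the reaction counts as stopped when no species that holds the solid substrate changes by six tenths of a point or more over the second half of the time

1. why nothing more happens at 2.0 h, or that something still does (for what has run out or reacted, a solid counts together with what of it has only dissolved) (it is still moving / all of the solid substrate has reacted / the coupling partner has run out first)
2. part of the solid substrate that has turned into other species by 2.0 h (what has only dissolved does not count)
3. product at 2.0 h, in percent of the solid substrate charged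
4. starting material at 2.0 h, in percent of the solid substrate charged

From 50.0 min on, the noon solid reads no more than 0.1%, so starting material and coupling partner each stand at the remainder after product. At equal amounts (second-order kinetics) the reciprocal of the share left climbs in a straight line, and in the noon run we read a climb of 0.0421 min⁻¹. That reading times the charge ratio is 0.0841 min⁻¹ for this flask.

That climb times the time is one dimensionless number, the time counted in first half-lives of the reaction, and at equal amounts the share left is one over one plus that number. Is one number enough? For the noon run it gives 16.5% left at 120 min, yet 18.8% was read, which amounts to a lag of 17.3 min.

We assume the solid leaves at the same molar pace, so twice the charge doubles the lag, and we reckon the solid gone by about 100 min, earlier than 2.0 h. Rate times the time after the lag gives 7.18, the tail number, so our reckoning leaves 12.2% starting material and a flask still moving.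

The forecast, slightly higher than our reckoning, gives 13% starting material, 87% product and 87% conversion, and says it is still moving: “the reaction is still moving”.

    solid substrate ⇌ starting material, rate k1*(cs1 - [starting material]) while solid is left; crystals form when [starting material] > cs1 (solubility = 1.20 M, k = 5.40 × 10⁻⁴ s⁻¹)
    starting material + coupling partner → product + by-product (k = 7.40 × 10⁻⁴ L mol⁻¹ s⁻¹)

The flask gives 13.3% starting material and 86.7% product at 2.0 h, and it is still moving. It has not come to rest: the same flask read at 3.0 h holds 7.80% starting material, where the tail number, grown with the time, gives 7.56%. At 20.0 h the tail number gives 1.01%. Ten times the time still adds 12 percentage points of product, reaching 99.0%, with 0.967% starting material remaining.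

The numbers in the tables are simulated for substances that don't exist, noise included.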